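**Conventions and assumptions**

- The carbocycle is numbered C1 (CH bearing the CMe2 group), C2 (CH bearing quinolone A), C3 (CH2), C4 (carbon bearing CH3 and O), C5 (CH2), C6 (CH bearing quinolone B). Ring A is the pyran closed by O-4 of quinolone A on CMe2; ring B is the pyran closed by O-4 of quinolone B on C4. In this numbering the target is (1R,2S,4R,6S). "Quinolone" means a 4-hydroxy (or 4-oxy)-1-methyl-2-oxo-1,2-dihydroquinolin-3-yl group.
- Assumption 1: ethyl esters serve as the spectator esters, because diethyl 4-oxocyclohexane-1,1-dicarboxylate (1) is a catalogue compound; no bond of the key step is affected.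
- Assumption 2: the sense of induction of a cinchona squaramide on this dienone cannot be derived from first principles. The pseudoenantiomer (quinine- or quinidine-derived) that delivers the drawn series is fixed in a first screen, and the route is written for it.

## The problem

The target (12) is a p-menthane-type cyclohexane whose C2 and C6 each carry C3 of a 4-oxy-1-methylquinolin-2-one unit; O-4 of quinolone A is tied to the CMe2 group on C1 (ring A, a trans-fused 2,2-dimethyldihydropyran) and O-4 of quinolone B to the methyl-bearing C4 (ring B, which makes a 2-oxabicyclo[3.3.1]nonane with the carbocycle). The four stereocentres (C1, C2, C4, C6) are not independent: the bridge forces the C4–O bond to be axial and cis to quinolone B, the two aryl-bearing carbons are trans to each other, and C1 holds its CMe2O group equatorial, trans to quinolone A and cis to quinolone B. What must be controlled is therefore the absolute sense of the trans C2/C6 pair and the pairing of each quinolone oxygen with its carbon. The pairing is a thermodynamic matter, because the target is the chair in which everything except the bridge is equatorial. Both ring ethers are tertiary alkyl ethers of a vinylogous acid and ionise in strong acid. The free hydroxyquinolone is acidic (pKa near 6), ambident (C3, O-4, O-2), and can leave a β-carbonyl position again by retro-conjugate addition under base. The enabling feature is that C2 and C6 are both β to C4: with a ketone at C4 and two identical esters on C1 the ring is a C2v-symmetric cross-conjugated dienone, and both aryl–CH bonds become conjugate additions of C3 of one nucleophile. The trans bis-adduct is C2-symmetric about the C1···C4 axis, so neither C1 nor C4 is stereogenic at that stage and the two esters are homotopic.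

## Retrosynthesis

**12 ⇒ 10 (through 11).** The bonds O-4(A)–CMe2 and O-4(B)–C4 are cut. Both carbons are tertiary, so the forward reaction is ionisation of two carbinols and capture by the two enol hydroxyls. Cutting here first removes both acid-labile ethers from every earlier step and leaves diol 10, which has no ring beyond the carbocycle and the two heteroaromatics. The forward step must pair the hydroxyls and cations correctly; reversibility of the closures and the all-equatorial shape of 12 are relied on for that.

**10 ⇒ 7.** Three C–CH3 bonds are cut: the methyl on C4 and both methyls of CMe2. Keto ester 7 delivers them by one organometallic operation on a ketone and an ester. Placing the methyl on C4 any earlier would destroy the carbonyl that the key step needs. The configuration of the new carbinol at C4 does not matter, since it is ionised in the next step. The forward step must add rather than enolise in the presence of two acidic hydroxyls.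

**7 ⇒ 5.** A second ester is put back on C1. A quaternary C1 is what keeps the dienone from tautomerising to a phenol, and two identical groups keep the symmetry. An unsymmetrical pair would make the dienone faces diastereotopic. The forward reaction is a Krapcho dealkoxycarbonylation, which cannot give stereoisomers here because the esters of 5 are homotopic and C1 of 7 is not stereogenic.

**5 ⇒ 2 + two molecules of 3 (through 4).** The bonds C2–C3(quinolone A) and C6–C3(quinolone B) are cut. Both are Michael bonds to the C4 ketone, so the achiral dienone 2 and the commercial quinolone 3 are the precursors. Forming only one aryl–CH bond at a time would require the carbocycle to be built around it; here all six ring carbons are bought together. The forward reaction must choose one β-face in the first addition and go trans in the second.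

**2 ⇒ 1.** No skeletal bond is cut; two C=C bonds are removed. Twofold dehydrogenation of commercial keto diester 1 with a hypervalent iodine oxidant is asked for, and the quaternary carbon guarantees that it stops at the dienone.

## Roads not taken

**Alternative 1:** carbene-catalysed [3+3] annulation. The cut is made in a ring-A lactone, at the C2–C3(quinolone A) bond and the O-4–acyl bond; the carbocycle does not yet exist. In the forward step a chiral aminoindanol-derived triazolium carbene and a diphenoquinone oxidant turn (2E,5E)-7-[(tert-butyldimethylsilyl)oxy]-5-methylhepta-2,5-dienal A2 into an unsaturated acyl azolium. Quinolone 3 attacks its β-carbon through C3 and then acylates through O-4, giving dihydropyranone A1.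

- Merits: the reaction type is well established for 1,3-dicarbonyl nucleophiles with high enantioselectivity, the β-carbon is unhindered, and acylation fixes the O-4 regiochemistry of ring A.
- Weak points: it makes one of the two aryl–CH bonds and one of four stereocentres. The six-membered carbocycle must still be closed between the lactone α-carbon and the allylic terminus, and quinolone B must be introduced there with control relative to C1 and C2. The enal A2 needs its own synthesis, and the lactone carbonyl must still be turned into CMe2 by methyl addition and re-closure.
- Comparison: this road is better in the confidence of its asymmetric step and in regiocontrol at oxygen. The chosen plan sets against that its symmetry: both aryl-bearing centres from one reagent in one flask, a ready-made carbocycle, and five steps in all. Its price is a doubly hindered conjugate addition.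

**Alternative 2:** quinolones last. The cut is made in 3,3'-(1,8-dihydroxy-p-menthane-3,5-diyl)bis(4-hydroxy-1-methylquinolin-2(1H)-one) A5, which is identical with diol 10, through both pyridone rings: two C3–C4 and two N1–C2 bonds. In the forward step the bis-enolate (LiN(SiMe3)2) of the bis-δ-lactone of 2,2'-(1,8-dihydroxy-p-menthane-3,5-diyl)diacetic acid A3 is C-acylated twice by N-methylisatoic anhydride A4. After loss of CO2 each anilide nitrogen attacks its lactone carbonyl, closing the pyridone and releasing the tertiary alkoxide.

- Merits: it arrives at the same diol as the chosen route, and no acidic hydroxyquinolone is present before the end, so the hazards of steps 3 and 4 below do not arise.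
- Weak points: all stereochemistry must already be in bis-lactone A3, whose enantioselective synthesis is a problem of the same size as the carbocycle of 12. The most direct access would be a double conjugate addition of an acetate equivalent to the same kind of dienone, followed by several adjustment steps. The key step must also succeed twice in one molecule against self-condensation and O-acylation by anhydride A4.
- Comparison: in the endgame this road is at least as good. The chosen plan answers that its stereo-defining step is also the step that brings in the heterocycles, from achiral commercial materials, and that the route is much shorter.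

**Alternative 3:** ring-closing metathesis. The cut is the C4=C5 bond of a cyclohexene. In the forward step second-generation Grubbs catalyst joins the vinyl group on C6 with the methallyl group on C2 of 3-[1-(4-hydroxy-1-methyl-2-oxo-1,2-dihydroquinolin-3-yl)prop-2-en-1-yl]-6-methyl-4-(2-methylprop-2-en-1-yl)-3,4-dihydro-2H-pyrano[3,2-c]quinoline-2,5(6H)-dione A6. Ethylene is lost and the cyclohexene-fused dihydropyranone A7, which carries quinolone B on the allylic ring CH, results.

- Merits: a dependable six-ring closure to a trisubstituted alkene, ring A already in place as a lactone with defined oxygen regiochemistry, and an alkene placed in A7 so that acid would add O-4 of quinolone B to the methyl-bearing carbon.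
- Weak points: the metathesis creates no stereocentre. The three contiguous centres C2, C1 and C6 of diene A6 must each be set beforehand, C6 under acyclic control next to an epimerisable lactone α-carbon. The chelating hydroxyquinolone beside the vinyl group may sequester the ruthenium carbene.
- Comparison: the ring-forming event itself is safer than the double addition of the chosen plan, which is a real advantage. The chosen plan sets against it that no ring has to be built, that stereocentres are set two at a time with mutual reinforcement, and that far fewer steps are needed.

Key step: step 2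

## Route

Step 1
Reactants: 1 diethyl 4-oxocyclohexane-1,1-dicarboxylate
Product: 2 diethyl 4-oxocyclohexa-2,5-diene-1,1-dicarboxylate
Conditions: IBX (4 equiv), DMSO–PhF 1:2, 75 °C
Reagents that add atoms: none
Why: Twofold α,β-dehydrogenation of a ketone with 2-iodoxybenzoic acid (IBX, a pentavalent iodine reagent); the quaternary C1 rules out aromatisation, so the reaction should stop at the cross-conjugated dienone, and no stereocentre is involved.

Step 2
Reactants: 2 diethyl 4-oxocyclohexa-2,5-diene-1,1-dicarboxylate; 3 4-hydroxy-1-methylquinolin-2(1H)-one (2.4 equiv)
Product: 5 diethyl (2R,6R)-2,6-bis(4-hydroxy-1-methyl-2-oxo-1,2-dihydroquinolin-3-yl)-4-oxocyclohexane-1,1-dicarboxylate (trans), via mono-adduct enone 4 (not isolated)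
Conditions: squaramide from 9-amino-9-deoxy-epi-quinine or -epi-quinidine and 3,5-bis(trifluoromethyl)aniline (10 mol %; pseudoenantiomer chosen for 2R,6R), CHCl3 (slurry), 25–40 °C
Reagents that add atoms: none
Why: Catalytic enantioselective Michael addition run twice: the quinuclidine nitrogen deprotonates 3 and holds its enolate as an ion pair while the squaramide NH groups bind the dienone carbonyl, C3 of the enolate attacks a β-carbon to give enone 4, and 4 accepts a second molecule of 3 at its remaining β-carbon. The closest known reactions are the organocatalytic C3-additions of 4-hydroxycoumarins and 4-hydroxyquinolones to cyclic enones and the desymmetrising Michael additions of 1,3-dicarbonyl compounds to 4,4-disubstituted cyclohexadienones. No ring is closed; two C–C bonds and two stereocentres are formed. Because 2 is C2v-symmetric its four β-faces fall into two homotopic pairs that are enantiotopic to each other, so the first centre (C6, R) is set only by the catalyst's choice between these pairs. The second centre (C2, R) is set by the substrate, since a nucleophile enters a 5-substituted cyclohexenone anti to that substituent, and by the catalyst, whose preferred local sense is the same as in the first addition, so the two influences are matched. The step needs face selectivity in the first addition and trans selectivity in the second; mono-adduct of the wrong hand is steered by the catalyst toward the separable meso cis isomer, which should raise the enantiopurity of 5 above that of the first addition. The geminal esters activate the flanking β-carbons inductively, and ethyl esters with a non-nucleophilic catalyst are chosen to hold back acyl transfer with aromatisation. Product 5 may rest as the bridged hemiketal of its axial quinolone hydroxyl with the ketone, a ring-chain tautomer that reacts as the ketone.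

Step 3
Reactants: 5 diethyl (2R,6R)-2,6-bis(4-hydroxy-1-methyl-2-oxo-1,2-dihydroquinolin-3-yl)-4-oxocyclohexane-1,1-dicarboxylate
Product: 7 ethyl (2S,6S)-2,6-bis(4-hydroxy-1-methyl-2-oxo-1,2-dihydroquinolin-3-yl)-4-oxocyclohexane-1-carboxylate, via half-ester acid 6 (not isolated)
Conditions: LiCl (3 equiv), H2O (3 equiv), DMSO, 150 °C
Reagents that add atoms: none
Why: Krapcho dealkoxycarbonylation of a 2,2-disubstituted malonate: chloride dealkylates one ester, carboxylate 6 loses CO2 and the ester enolate is protonated by water or by a neighbouring quinolone hydroxyl. The two esters of 5 are exchanged by its C2 axis and C1 of 7 is not stereogenic, so a single product is expected; C2 and C6 are untouched, and their descriptors change from R to S only through a change of priorities.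

Step 4
Reactants: 7 ethyl (2S,6S)-2,6-bis(4-hydroxy-1-methyl-2-oxo-1,2-dihydroquinolin-3-yl)-4-oxocyclohexane-1-carboxylate
Product: 10 diol 2-[(2S,6S)-4-hydroxy-4-methyl-2,6-bis(4-hydroxy-1-methyl-2-oxo-1,2-dihydroquinolin-3-yl)cyclohexyl]propan-2-ol (ring hydroxyl cis to the hydroxypropyl group), via hydroxy ester 8 (not isolated), via methyl ketone carbinol 9 (not isolated)
Conditions: MeMgBr (10 equiv), CeCl3 (3 equiv), THF, −78 → 25 °C; then aq. NH4Cl
Reagents that add atoms: methylmagnesium bromide, C[Mg]Br
Why: Cerium trichloride-promoted Grignard addition: two equivalents are spent on the acidic hydroxyls (the resulting salts shield the lactam carbonyls), the ketone reacts first (8) and the ester follows through methyl ketone 9, with CeCl3 suppressing enolisation. Methyl should enter C4 equatorially, anti to the axial quinolone, but this carbinol configuration is erased in step 5; any material whose ester has lactonised onto a quinolone oxygen is opened to the same carbinol.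

Step 5
Reactants: 10 diol 2-[(2S,6S)-4-hydroxy-4-methyl-2,6-bis(4-hydroxy-1-methyl-2-oxo-1,2-dihydroquinolin-3-yl)cyclohexyl]propan-2-ol
Product: 12 target CNP0229685.8, carbocycle (1R,2S,4R,6S), ring A trans-fused and ring B bridging C4 and C6, via ring-B ether carbinol 11 (not isolated)
Conditions: TsOH·H2O (0.5 equiv), toluene, 80 °C
Reagents that add atoms: none
Why: Acid-catalysed double cyclodehydration through the two tertiary cations (or the alkenes in equilibrium with them), each captured by a quinolone O-4 hydroxyl to close a six-membered ether. Ring B can only form cis to the axial quinolone at C6, which fixes C4, and the CMe2 cation is taken by the trans-disposed quinolone A, which fixes C1 with the CMe2O group equatorial. Because tertiary ethers of this vinylogous acid re-ionise under the conditions, the pairing is under thermodynamic control and should settle on 12; the other pairing needs an axial CMe2O group and a cis ring fusion.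

## Compound list

1 | diethyl 4-oxocyclohexane-1,1-dicarboxylate | CCOC(=O)C1(C(=O)OCC)CCC(=O)CC1 | starting material
2 | diethyl 4-oxocyclohexa-2,5-diene-1,1-dicarboxylate | CCOC(=O)C1(C(=O)OCC)C=CC(=O)C=C1 | intermediate
3 | 4-hydroxy-1-methylquinolin-2(1H)-one | Cn1c(=O)cc(O)c2ccccc21 | starting material
4 | diethyl (6R)-6-(4-hydroxy-1-methyl-2-oxo-1,2-dihydroquinolin-3-yl)-4-oxocyclohex-2-ene-1,1-dicarboxylate | CCOC(=O)C1(C(=O)OCC)C=CC(=O)C[C@@H]1c1c(O)c2ccccc2n(C)c1=O | intermediate (not isolated)
5 | diethyl (2R,6R)-2,6-bis(4-hydroxy-1-methyl-2-oxo-1,2-dihydroquinolin-3-yl)-4-oxocyclohexane-1,1-dicarboxylate | CCOC(=O)C1(C(=O)OCC)[C@@H](c2c(O)c3ccccc3n(C)c2=O)CC(=O)C[C@@H]1c1c(O)c2ccccc2n(C)c1=O | intermediate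
6 | (2R,6R)-1-(ethoxycarbonyl)-2,6-bis(4-hydroxy-1-methyl-2-oxo-1,2-dihydroquinolin-3-yl)-4-oxocyclohexane-1-carboxylic acid | CCOC(=O)C1(C(=O)O)[C@@H](c2c(O)c3ccccc3n(C)c2=O)CC(=O)C[C@@H]1c1c(O)c2ccccc2n(C)c1=O | intermediate (not isolated)
7 | ethyl (2S,6S)-2,6-bis(4-hydroxy-1-methyl-2-oxo-1,2-dihydroquinolin-3-yl)-4-oxocyclohexane-1-carboxylate (C1 not stereogenic) | CCOC(=O)C1[C@@H](c2c(O)c3ccccc3n(C)c2=O)CC(=O)C[C@@H]1c1c(O)c2ccccc2n(C)c1=O | intermediate
8 | ethyl (2S,6S)-4-hydroxy-4-methyl-2,6-bis(4-hydroxy-1-methyl-2-oxo-1,2-dihydroquinolin-3-yl)cyclohexane-1-carboxylate, hydroxyl cis to the ester | CCOC(=O)[C@@H]1[C@@H](c2c(O)c3ccccc3n(C)c2=O)C[C@@](O)(C)C[C@@H]1c1c(O)c2ccccc2n(C)c1=O | intermediate (not isolated)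
9 | 1-[(2S,6S)-4-hydroxy-4-methyl-2,6-bis(4-hydroxy-1-methyl-2-oxo-1,2-dihydroquinolin-3-yl)cyclohexyl]ethan-1-one, hydroxyl cis to the acetyl group | CC(=O)[C@@H]1[C@@H](c2c(O)c3ccccc3n(C)c2=O)C[C@@](O)(C)C[C@@H]1c1c(O)c2ccccc2n(C)c1=O | intermediate (not isolated)
10 | 2-[(2S,6S)-4-hydroxy-4-methyl-2,6-bis(4-hydroxy-1-methyl-2-oxo-1,2-dihydroquinolin-3-yl)cyclohexyl]propan-2-ol, ring hydroxyl cis to the hydroxypropyl group | CC(C)(O)[C@@H]1[C@@H](c2c(O)c3ccccc3n(C)c2=O)C[C@@](O)(C)C[C@@H]1c1c(O)c2ccccc2n(C)c1=O | intermediate
11 | ring-B ether carbinol: 10 with O-4 of the C6 quinolone bonded to C4 in place of the ring hydroxyl (2-oxabicyclo[3.3.1]nonane, C4–O cis to the C6 aryl bond; C2 and C6 S), C1 still bearing C(CH3)2OH, C2 quinolone free | CC(C)(O)[C@@H]1[C@@H](c3c(O)c4ccccc4n(C)c3=O)C[C@@]2(C)C[C@@H]1c1c(c3ccccc3n(C)c1=O)O2 | intermediate (not isolated)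
12 | CNP0229685.8: 11 with O-4 of the C2 quinolone bonded to the CMe2 carbon (ring A, trans-fused); carbocycle (1R,2S,4R,6S) | Cn1c(=O)c2c(c3ccccc31)OC(C)(C)[C@@H]1[C@@H]2C[C@@]2(C)C[C@@H]1c1c(c3ccccc3n(C)c1=O)O2 | target

## Step count and least certain steps

Total: 5 steps. Longest linear sequence: 5 steps (from 1).

**Step 2 (key step).** The second addition may stall, because its β-carbon lies between a quaternary carbon and an aryl-bearing carbon and the mono-adduct can park itself by internal oxa-Michael closure. Hydrogen-bond activation may also discriminate the β-faces of an unactivated dienone poorly. Acyl transfer from the geminal diester with aromatisation may consume the dienone. Fallback (from 2, back at 5): covalent activation and two separate operations. 9-Amino-9-deoxy-epi-quinine or -epi-quinidine (20 mol %; the pseudoenantiomer that gives the 6R enone) with CF3CO2H (40 mol %) converts 2 into its iminium ion, the established activation for C3-additions of 4-hydroxycoumarins to cyclohexenones. With one equivalent of 3 this should stop at 4, which is isolated. The second addition is then run on pure 4 with 3 and catalytic DABCO at higher concentration and temperature, relying only on the anti preference imposed by the aryl group. No compound outside the route is made, which is recorded as F0.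

**Step 3.** At 150 °C a ketone enolate, or the ester enolate formed on decarboxylation, may expel a quinolone by retro-conjugate addition before it is protonated. Fallback (from 5, back at 7): remove the ester under acid, where no enolate exists. Aqueous HCl (6 M) in acetic acid at reflux hydrolyses the diester, helped by a neighbouring quinolone hydroxyl that can lactonise onto an ester and offer an easily hydrolysed enol ester. The malonic acid decarboxylates in the same pot to (2S,6S)-2,6-bis(4-hydroxy-1-methyl-2-oxo-1,2-dihydroquinolin-3-yl)-4-oxocyclohexane-1-carboxylic acid F1. Fischer esterification (EtOH, H2SO4 cat., reflux) returns 7.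

**Step 4.** Deprotonation next to the ketone in place of addition would open the way to loss of a quinolone. The polyanionic magnesium salts may be poorly soluble, and addition to the ester, flanked by two aryl-bearing carbons, may stop at the methyl ketone stage through enolisation. Fallback (from 7, back at 10): take the acidic hydroxyls out of play. MOMCl and iPr2NEt in CH2Cl2 give ethyl (2S,6S)-2,6-bis[4-(methoxymethoxy)-1-methyl-2-oxo-1,2-dihydroquinolin-3-yl]-4-oxocyclohexane-1-carboxylate F2, whose aryl groups can no longer leave as stabilised anions and which reacts as a neutral, soluble species. MeMgBr/CeCl3 in THF then gives 2-[(2S,6S)-4-hydroxy-4-methyl-2,6-bis[4-(methoxymethoxy)-1-methyl-2-oxo-1,2-dihydroquinolin-3-yl]cyclohexyl]propan-2-ol F3. Aqueous HCl in THF at 0–25 °C removes both acetals to give 10.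

**Step 5.** Under kinetic control the hydroxyls and cations may pair the other way (quinolone B on CMe2, quinolone A on C4), closure may occur through the lactam oxygen O-2, or elimination to alkenes may outrun closure. Fallback (from 7, back at 11): close the rings one at a time, so that each closure has a single cation to serve. The addition of MeMgBr (3.5 equiv)/CeCl3 at −78 °C is stopped after the ketone has reacted, and hydroxy ester 8 is isolated. TsOH in toluene then closes ring B alone and gives the ethyl ester corresponding to 11 (CO2Et in place of C(CH3)2OH at C1, ring B closed, C2 quinolone free) F4. The quinolone cis to the ester is expected to take the bridge, because only then does the ester stay equatorial. MeMgBr/CeCl3 converts the ester into carbinol 11, and the step-5 conditions then close ring A, for which one hydroxyl and one cation remain.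

## Further compounds

F0 | step 2 | none | none
F1 | step 3 | (2S,6S)-2,6-bis(4-hydroxy-1-methyl-2-oxo-1,2-dihydroquinolin-3-yl)-4-oxocyclohexane-1-carboxylic acid | OC(=O)C1[C@@H](c2c(O)c3ccccc3n(C)c2=O)CC(=O)C[C@@H]1c1c(O)c2ccccc2n(C)c1=O
F2 | step 4 | ethyl (2S,6S)-2,6-bis[4-(methoxymethoxy)-1-methyl-2-oxo-1,2-dihydroquinolin-3-yl]-4-oxocyclohexane-1-carboxylate | CCOC(=O)C1[C@@H](c2c(OCOC)c3ccccc3n(C)c2=O)CC(=O)C[C@@H]1c1c(OCOC)c2ccccc2n(C)c1=O
F3 | step 4 | 2-[(2S,6S)-4-hydroxy-4-methyl-2,6-bis[4-(methoxymethoxy)-1-methyl-2-oxo-1,2-dihydroquinolin-3-yl]cyclohexyl]propan-2-ol, ring hydroxyl cis to the hydroxypropyl group | CC(C)(O)[C@@H]1[C@@H](c2c(OCOC)c3ccccc3n(C)c2=O)C[C@@](O)(C)C[C@@H]1c1c(OCOC)c2ccccc2n(C)c1=O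
F4 | step 5 | ethyl ester corresponding to 11 (CO2Et in place of C(CH3)2OH at C1; ring B closed; C2 quinolone free) | CCOC(=O)[C@@H]1[C@@H](c3c(O)c4ccccc4n(C)c3=O)C[C@@]2(C)C[C@@H]1c1c(c3ccccc3n(C)c1=O)O2
A1 | alternative 1 | (4S)-4-[(E)-4-(tert-butyldimethylsilyloxy)-2-methylbut-2-en-1-yl]-6-methyl-3,4-dihydro-2H-pyrano[3,2-c]quinoline-2,5(6H)-dione | Cn1c(=O)c2c(c3ccccc31)OC(=O)C[C@@H]2C/C(C)=C/CO[Si](C)(C)C(C)(C)C
A2 | alternative 1 | (2E,5E)-7-[(tert-butyldimethylsilyl)oxy]-5-methylhepta-2,5-dienal | O=C/C=C/C/C(C)=C/CO[Si](C)(C)C(C)(C)C
A3 | alternative 2 | bis-δ-lactone of 2,2'-(1,8-dihydroxy-p-menthane-3,5-diyl)diacetic acid | O=C1OC(C)(C)[C@@H]2[C@@H](C1)C[C@@]1(C)C[C@@H]2CC(=O)O1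
A4 | alternative 2 | N-methylisatoic anhydride (1-methyl-2H-3,1-benzoxazine-2,4(1H)-dione) | CN1C(=O)OC(=O)c2ccccc12
A5 | alternative 2 | 3,3'-(1,8-dihydroxy-p-menthane-3,5-diyl)bis(4-hydroxy-1-methylquinolin-2(1H)-one), identical with 10 | CC(C)(O)[C@@H]1[C@@H](c2c(O)c3ccccc3n(C)c2=O)C[C@@](O)(C)C[C@@H]1c1c(O)c2ccccc2n(C)c1=O
A6 | alternative 3 | 3-[1-(4-hydroxy-1-methyl-2-oxo-1,2-dihydroquinolin-3-yl)prop-2-en-1-yl]-6-methyl-4-(2-methylprop-2-en-1-yl)-3,4-dihydro-2H-pyrano[3,2-c]quinoline-2,5(6H)-dione | Cn1c(=O)c2c(c3ccccc31)OC(=O)[C@@H]([C@H](C=C)c1c(O)c3ccccc3n(C)c1=O)[C@@H]2CC(C)=C
A7 | alternative 3 | cyclohexene-fused dihydropyranone carrying quinolone B on the allylic ring CH | Cn1c(=O)c2c(c3ccccc31)OC(=O)[C@@H]1[C@@H]2CC(C)=C[C@@H]1c1c(O)c2ccccc2n(C)c1=O
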